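The numbers in the tables are calculated for an exercise.

4 questions stand over this flask, and one ratio carries them.

| flask | starting material | partner | remark | time |
|---|---|---|---|---|
| west | 1 M | 0.90 M | run made earlier |  |
| flask | 1.0 M | 1.80 M |  | 20 h |

west run (percent of the starting material charged)

| time / h | starting material / % | target / % | side product / % |
|---|---|---|---|
| 2.00 | 95.9 | 2.6 | 2.6 |
| 6.00 | 86.9 | 6.8 | 7.0 |
| 10.0 | 78.3 | 9.9 | 11.0 |
| 15.0 | 70.1 | 14.6 | 15.3 |

(readings scatter by 0.3 percentage points)

* the state of affairs at 20 h: stopped, and by what, or still going (the partner has run out first / forward and back rates have come level / all of the starting material has reacted / it is still moving)
* how much of the starting material has reacted by 20 h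
* how much target there is at 20 h, in percent of the starting material charged
* how much side product there is at 20 h, in percent of the starting material charged

- steps thought possible: starting material -> side product; starting material -> decomposition product; starting material + partner -> target
- the reaction counts as stopped when no species that holds the starting material changes by six tenths of a point or more over the second half of the time

Starting material goes to side product at a rate proportional to [starting material], and to target at a rate proportional to [starting material][partner]. In the ratio of these rates [starting material] cancels, leaving [partner] times a constant, the selectivity factor.

The west run gives a reading of it. At 15.0 h it holds 14.6% target against 15.3% side product, a ratio of 0.954. Its readings sum to 100%, so no decomposition shows. Each target made uses one partner, so [partner] averaged about 0.827 M. The selectivity factor, target formed per side product formed per molar of partner, is therefore 1.15 M⁻¹. In the west run starting material decayed with a constant, read as first order, of 0.0237 h⁻¹. Dividing that by one plus the ratio leaves 0.0121 h⁻¹ for the side product path.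

In the flask the ratio starts at 2.08, so target forms at first twice as fast as side product. But the ratio drifts down as partner is used. Holding it at the starting value gives 35.5% target by 20 h. Mean [partner] in the flask is then about 1.62 M, and the mean ratio 1.87. With that ratio, this reckoning gives 50.2% reacted, 32.7% target and 17.5% side product. Starting material falls about 21 percentage points over the second half of the time, and [partner] ends near 1.47 M, so the flask is still moving.

The forecast, whose figures differ from those of this reckoning, says it is still moving, with 50% reacted, 32.4% target and 17.6% side product: “Partner remains in excess and starting material is still falling quickly”.

The computed flask at 20 h: it is still moving, with 50.0% reacted, 32.7% target and 17.2% side product.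

    starting material → side product (k = 0.0120 h⁻¹)
    starting material → decomposition product (k = 1.20 × 10⁻⁴ h⁻¹)
    starting material + partner → target (k = 0.0140 M⁻¹ h⁻¹)

Left for 200 h, the flask holds 62.7% target and 36.7% side product, with partner at 65.2% of its charge. The selectivity factor puts the momentary ratio there at 1.35, lower than the 1.71 of the accumulated amounts.

In the neighbour flask with 0.72 M of partner, the ratio starts at 0.831 and averages 0.737, which gives 34.4% reacted, 14.6% target and 19.8% side product. That flask computes to 34.4%, 14.7% and 19.5%.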